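Ring A is a phloroglucinol in which the ether carbon (carbon 4) sits between two hydroxyl carbons (carbons 3 and 5). Carbons 3, 4 and 5 are therefore read as an aryloxymalonyl unit and carbons 2, 1 and 6 as an acetone unit. One methoxide-mediated double Claisen condensation of an aryloxymalonate with dimethyl 3-oxopentanedioate forms the bonds between carbons 2 and 3 and between carbons 5 and 6 and closes ring A, so the crowded terminal ether arises from a plain phenol alkylation. The precursor is the dimethyl malonate ether on the terminal oxygen of ring B of the permethylated heptamer of rings B to H, assembled convergently by copper-mediated ether couplings.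

Key step: step 12

Remarks and assumptions on the chemistry:
- Rings are lettered A to H from the 2,4,6-trihydroxyphenoxy end. Ring A is numbered so that carbon 4 bears the ether oxygen, carbons 1, 3 and 5 bear hydroxyls and carbons 2 and 6 bear hydrogen. In rings B to H, position 1 is the carbon bonded to the oxygen that leads toward ring A.
- The seven ether links are: ring A carbon 4 to ring B position 1; ring B position 4 to ring C position 1; ring C position 2 to ring D position 1; ring D position 4 to ring E position 1; ring E position 2 to ring F position 1; ring F position 4 to ring G position 1; ring G position 2 to ring H position 1.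
- The target re-derived from its SMILES is C48H34O28, with 21 hydroxyls, 7 diaryl ether oxygens and no stereocentre. Rings C, E and G are pentaoxygenated with one ring hydrogen each.
- The eighteen hydroxyls of rings B to H are carried as methyl ethers. The position 1 oxygen of ring B is carried as a formyl group until the last coupling is done, so only one phenol is present in any coupling.
- The five starting materials, and the 2-iodo-1,3,5-trimethoxybenzene used in the first fallback, are assumed to be catalogue items. All copper-catalysed steps are run under argon unless oxygen is stated.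

Step 1
Reactants: 1 2,3,4-trimethoxyphenol
Product: 2 6-iodo-2,3,4-trimethoxyphenol
Conditions: iodine, NaHCO3, THF/H2O, 0 °C → rt
Reagents that add atoms: iodine, II
Why: Electrophilic aromatic iodination through the phenoxide should place iodine at position 6, the only free position ortho or para to the phenoxide oxygen (position 4 is blocked and position 5 is meta), which fixes the halide/oxygen pattern of rings C, E and G.

Step 2
Reactants: 2 6-iodo-2,3,4-trimethoxyphenol
Product: 3 1-iodo-3,4,5-trimethoxy-2-(methoxymethoxy)benzene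
Conditions: NaH, THF, 0 °C; MOMCl, 0 °C → rt
Reagents that add atoms: chloromethyl methyl ether, COCCl
Why: Williamson-type O-alkylation of the sodium phenoxide gives a base-stable acetal that keeps the oxygen destined for position 2 of rings C and E silent during the copper couplings and is removable with dilute acid beside methyl ethers.

Step 3
Reactants: 2 6-iodo-2,3,4-trimethoxyphenol; 4 (3,4,5-trimethoxyphenyl)boronic acid
Product: 5 1-iodo-3,4,5-trimethoxy-2-(3,4,5-trimethoxyphenoxy)benzene (rings G and H; iodide at position 1 of ring G)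
Conditions: Cu(OAc)2 (50 mol%), pyridine, 4 Å MS, CH2Cl2, oxygen (1 atm), rt
Reagents that add atoms: none
Why: Chan–Lam coupling (aryl transfer from boron to a divalent copper phenoxide, then oxidation and C–O reductive elimination) proceeds at room temperature with 2,6-disubstituted ortho-halophenols and leaves the C–I bond untouched, so the ether between position 2 of ring G and position 1 of ring H forms without a protecting group.

Step 4
Reactants: 6 4-bromo-2,6-dimethoxyphenol; 3 1-iodo-3,4,5-trimethoxy-2-(methoxymethoxy)benzene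
Product: 7 5-bromo-1,3-dimethoxy-2-[3,4,5-trimethoxy-2-(methoxymethoxy)phenoxy]benzene (two-ring block used twice; bromide para to the new ether)
Conditions: CuI (10 mol%), picolinic acid (20 mol%), K3PO4, DMSO, 80 °C
Reagents that add atoms: none
Why: Ligand-accelerated Ullmann diaryl ether coupling of a hindered phenoxide with an aryl iodide should be chemoselective, because C–I reacts faster than C–Br at 80 °C and the only bromide initially present sits on the electron-rich phenoxide ring; a slight excess of 3 is used.

Step 5
Reactants: 6 4-bromo-2,6-dimethoxyphenol; 5 1-iodo-3,4,5-trimethoxy-2-(3,4,5-trimethoxyphenoxy)benzene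
Product: 8 5-bromo-1,3-dimethoxy-2-[3,4,5-trimethoxy-2-(3,4,5-trimethoxyphenoxy)phenoxy]benzene (rings F to H; bromide at position 1 of ring F)
Conditions: CuI (10 mol%), picolinic acid (20 mol%), K3PO4, DMSO, 80 °C
Reagents that add atoms: none
Why: The same iodide-selective Ullmann coupling as in step 4 forms the ether between position 4 of ring F and position 1 of ring G and keeps the ring F bromide for the final fragment union.

Step 6
Reactants: 7 5-bromo-1,3-dimethoxy-2-[3,4,5-trimethoxy-2-(methoxymethoxy)phenoxy]benzene
Product: 11 4-(2-hydroxy-3,4,5-trimethoxyphenoxy)-3,5-dimethoxybenzaldehyde (rings B and C; formyl on ring B; hydroxyl on ring C), via aryllithium 9 (not isolated), via MOM-protected aldehyde 10 (not isolated)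
Conditions: n-BuLi, THF, −78 °C; DMF, −78 → 0 °C; then 3 M HCl, THF, 50 °C
Reagents that add atoms: N,N-dimethylformamide, CN(C)C=O
Why: Bromine–lithium exchange and formylation of the aryllithium with DMF (Bouveault aldehyde synthesis) install the masked position 1 oxygen of ring B as a formyl group, and the acidic work-up releases the aldehyde and hydrolyses the MOM acetal in the same flask.

Step 7
Reactants: 11 4-(2-hydroxy-3,4,5-trimethoxyphenoxy)-3,5-dimethoxybenzaldehyde; 7 5-bromo-1,3-dimethoxy-2-[3,4,5-trimethoxy-2-(methoxymethoxy)phenoxy]benzene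
Product: 12 tetramer aldehyde of rings B to E as its MOM ether (formyl on ring B; OMOM at position 2 of ring E)
Conditions: CuI (20 mol%), N,N-dimethylglycine (40 mol%), Cs2CO3, 1,4-dioxane, 95 °C
Reagents that add atoms: none
Why: Ullmann-type C–O coupling of an unhindered aryl bromide with the ring C phenoxide, the only phenol present, forms the ether between position 2 of ring C and position 1 of ring D; low-polarity dioxane is chosen so that an SNAr-type (Smiles) aryl shift of the formyl-bearing ring B is disfavoured.

Step 8
Reactants: 12 tetramer aldehyde of rings B to E as its MOM ether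
Product: 13 tetramer aldehyde phenol of rings B to E (formyl on ring B; hydroxyl at position 2 of ring E)
Conditions: 3 M HCl, THF, 50 °C
Reagents that add atoms: none
Why: Acid-catalysed acetal hydrolysis removes the MOM group while aryl methyl ethers, diaryl ethers and the aldehyde are inert to dilute aqueous acid.

Step 9
Reactants: 13 tetramer aldehyde phenol of rings B to E; 8 5-bromo-1,3-dimethoxy-2-[3,4,5-trimethoxy-2-(3,4,5-trimethoxyphenoxy)phenoxy]benzene
Product: 14 permethylated heptamer aldehyde of rings B to H (formyl on ring B)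
Conditions: CuI (20 mol%), N,N-dimethylglycine (40 mol%), Cs2CO3, 1,4-dioxane, 100 °C
Reagents that add atoms: none
Why: The same Ullmann-type coupling joins the ring E phenoxide of the tetramer to the unhindered ring F bromide; ring D next to the phenoxide carries no activating group, so no aryl migration is expected.

Step 10
Reactants: 14 permethylated heptamer aldehyde of rings B to H
Product: 16 permethylated heptamer phenol of rings B to H (free hydroxyl at position 1 of ring B), via aryl formate 15 (not isolated)
Conditions: mCPBA, CH2Cl2, 0 °C → rt; then K2CO3 (cat.), MeOH, rt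
Reagents that add atoms: meta-chloroperoxybenzoic acid, OOC(=O)c1cccc(Cl)c1
Why: Baeyer–Villiger (Dakin-type) oxidation of the aldehyde should proceed with migration of the electron-rich para-aryloxy ring B to give the formate, which methanolysis converts into the ring B phenol.

Step 11
Reactants: 16 permethylated heptamer phenol of rings B to H; 17 dimethyl bromomalonate
Product: 18 dimethyl 2-aryloxymalonate of the permethylated heptamer of rings B to H (key-step precursor)
Conditions: K2CO3, acetone, 50 °C
Reagents that add atoms: none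
Why: Williamson O-alkylation of the unhindered ring B phenoxide at the sp3 carbon of the bromomalonate makes the future ether between ring A carbon 4 and ring B before ring A exists; about 1.1 equiv of 17 limits over-alkylation of the acidic product.

Step 12
Reactants: 18 dimethyl 2-aryloxymalonate of the permethylated heptamer of rings B to H; 19 dimethyl 3-oxopentanedioate
Product: 21 octamer with ring A as dimethyl 2,4,6-trihydroxy-5-aryloxybenzene-1,3-dicarboxylate, via open-chain dioxoheptanedioate triester 20 (not isolated)
Conditions: 19 (3 equiv), NaOMe (4 equiv), MeOH then toluene, distil off MeOH, 110 °C, Ar; then 1 M HCl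
Reagents that add atoms: none
Why: NaOMe deprotonates 19, the more acidic partner, and its enolate carbon attacks one ester of 18 in an intermolecular Claisen condensation (bond between ring A carbons 2 and 3) to give 20 after loss of methoxide. The remaining CH2 enolate of 20 attacks the second malonate ester in a 6-exo-trig Dieckmann closure (bond between ring A carbons 5 and 6), and the cyclohexane-1,3,5-trione tautomerises to the phloroglucinol, whose deprotonation is the irreversible sink. The closest known reaction type is the classical alkoxide-mediated condensation of a malonic ester with an acetonedicarboxylic ester to a phloroglucinol dicarboxylate. No stereocentre is formed. The step needs C- rather than O-acylation and must outrun retro-Claisen cleavage and self-condensation of 19: matched methyl esters and methoxide keep O-acyl and pyranone by-products reversible, removal of MeOH and aromatisation pull the equilibria forward, excess 19 compensates for its self-condensation, and 18 and 19 are the only acidic species because every other hydroxyl is a methyl ether.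

Step 13
Reactants: 21 octamer with ring A as dimethyl 2,4,6-trihydroxy-5-aryloxybenzene-1,3-dicarboxylate
Product: 23 octamer with free ring A triol and rings B to H permethylated, via ring A diacid 22 (not isolated)
Conditions: 2 M KOH (aq), 1,4-dioxane, 100 °C, Ar; then HCl to pH 1, 60 °C
Reagents that add atoms: none
Why: Saponification followed by acidification gives a 2,4,6-trihydroxyisophthalic acid that should lose both carboxyl groups on gentle warming through its keto (beta-keto acid) tautomers; this is the classical ester hydrolysis and decarboxylation of phloroglucinol carboxylates.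

Step 14
Reactants: 23 octamer with free ring A triol and rings B to H permethylated
Product: 24 CNP0206369.0 (target)
Conditions: BBr3 (excess), CH2Cl2, −78 °C → rt, Ar; then MeOH/H2O, 0 °C
Reagents that add atoms: none
Why: Lewis-acid demethylation (BBr3 cleavage of aryl methyl ethers through borate esters and bromide attack on methyl) should unmask all eighteen hydroxyls while leaving the diaryl ether bonds intact.

Compound list
1 | 2,3,4-trimethoxyphenol | COc1ccc(O)c(OC)c1OC | starting material
2 | 6-iodo-2,3,4-trimethoxyphenol | Oc1c(I)cc(OC)c(OC)c1OC | intermediate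
3 | 1-iodo-3,4,5-trimethoxy-2-(methoxymethoxy)benzene | COCOc1c(I)cc(OC)c(OC)c1OC | intermediate
4 | (3,4,5-trimethoxyphenyl)boronic acid | OB(O)c1cc(OC)c(OC)c(OC)c1 | starting material
5 | 1-iodo-3,4,5-trimethoxy-2-(3,4,5-trimethoxyphenoxy)benzene | Ic1cc(OC)c(OC)c(OC)c1Oc1cc(OC)c(OC)c(OC)c1 | intermediate
6 | 4-bromo-2,6-dimethoxyphenol | Oc1c(OC)cc(Br)cc1OC | starting material
7 | 5-bromo-1,3-dimethoxy-2-[3,4,5-trimethoxy-2-(methoxymethoxy)phenoxy]benzene | Brc1cc(OC)c(Oc2cc(OC)c(OC)c(OC)c2OCOC)c(OC)c1 | intermediate
8 | 5-bromo-1,3-dimethoxy-2-[3,4,5-trimethoxy-2-(3,4,5-trimethoxyphenoxy)phenoxy]benzene | Brc1cc(OC)c(Oc2cc(OC)c(OC)c(OC)c2Oc2cc(OC)c(OC)c(OC)c2)c(OC)c1 | intermediate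
9 | {3,5-dimethoxy-4-[3,4,5-trimethoxy-2-(methoxymethoxy)phenoxy]phenyl}lithium | [Li]c1cc(OC)c(Oc2cc(OC)c(OC)c(OC)c2OCOC)c(OC)c1 | intermediate
10 | 3,5-dimethoxy-4-[3,4,5-trimethoxy-2-(methoxymethoxy)phenoxy]benzaldehyde | O=Cc1cc(OC)c(Oc2cc(OC)c(OC)c(OC)c2OCOC)c(OC)c1 | intermediate
11 | 4-(2-hydroxy-3,4,5-trimethoxyphenoxy)-3,5-dimethoxybenzaldehyde | O=Cc1cc(OC)c(Oc2cc(OC)c(OC)c(OC)c2O)c(OC)c1 | intermediate
12 | 4-{2-[3,5-dimethoxy-4-(3,4,5-trimethoxy-2-(methoxymethoxy)phenoxy)phenoxy]-3,4,5-trimethoxyphenoxy}-3,5-dimethoxybenzaldehyde (tetramer of rings B to E; methoxymethyl ether at position 2 of ring E) | O=Cc1cc(OC)c(Oc2cc(OC)c(OC)c(OC)c2Oc2cc(OC)c(Oc3cc(OC)c(OC)c(OC)c3OCOC)c(OC)c2)c(OC)c1 | intermediate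
13 | 4-{2-[4-(2-hydroxy-3,4,5-trimethoxyphenoxy)-3,5-dimethoxyphenoxy]-3,4,5-trimethoxyphenoxy}-3,5-dimethoxybenzaldehyde (tetramer of rings B to E; hydroxyl at position 2 of ring E) | O=Cc1cc(OC)c(Oc2cc(OC)c(OC)c(OC)c2Oc2cc(OC)c(Oc3cc(OC)c(OC)c(OC)c3O)c(OC)c2)c(OC)c1 | intermediate
14 | permethylated heptamer of rings B to H with a formyl group at position 1 of ring B | O=Cc1cc(OC)c(Oc2cc(OC)c(OC)c(OC)c2Oc2cc(OC)c(Oc3cc(OC)c(OC)c(OC)c3Oc3cc(OC)c(Oc4cc(OC)c(OC)c(OC)c4Oc4cc(OC)c(OC)c(OC)c4)c(OC)c3)c(OC)c2)c(OC)c1 | intermediate
15 | permethylated heptamer of rings B to H as the formate ester at position 1 of ring B | O=COc1cc(OC)c(Oc2cc(OC)c(OC)c(OC)c2Oc2cc(OC)c(Oc3cc(OC)c(OC)c(OC)c3Oc3cc(OC)c(Oc4cc(OC)c(OC)c(OC)c4Oc4cc(OC)c(OC)c(OC)c4)c(OC)c3)c(OC)c2)c(OC)c1 | intermediate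
16 | permethylated heptamer of rings B to H with a free hydroxyl at position 1 of ring B | Oc1cc(OC)c(Oc2cc(OC)c(OC)c(OC)c2Oc2cc(OC)c(Oc3cc(OC)c(OC)c(OC)c3Oc3cc(OC)c(Oc4cc(OC)c(OC)c(OC)c4Oc4cc(OC)c(OC)c(OC)c4)c(OC)c3)c(OC)c2)c(OC)c1 | intermediate
17 | dimethyl bromomalonate | COC(=O)C(Br)C(=O)OC | starting material
18 | dimethyl 2-aryloxymalonate of the permethylated heptamer of rings B to H (malonate on the position 1 oxygen of ring B) | COC(=O)C(C(=O)OC)Oc1cc(OC)c(Oc2cc(OC)c(OC)c(OC)c2Oc2cc(OC)c(Oc3cc(OC)c(OC)c(OC)c3Oc3cc(OC)c(Oc4cc(OC)c(OC)c(OC)c4Oc4cc(OC)c(OC)c(OC)c4)c(OC)c3)c(OC)c2)c(OC)c1 | intermediate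
19 | dimethyl 3-oxopentanedioate | COC(=O)CC(=O)CC(=O)OC | starting material
20 | dimethyl 2-aryloxy-4-(methoxycarbonyl)-3,5-dioxoheptanedioate of the heptamer (open-chain C-acylation adduct; enolised, no defined configuration at carbons 2 and 4) | COC(=O)CC(=O)C(C(=O)OC)C(=O)C(C(=O)OC)Oc1cc(OC)c(Oc2cc(OC)c(OC)c(OC)c2Oc2cc(OC)c(Oc3cc(OC)c(OC)c(OC)c3Oc3cc(OC)c(Oc4cc(OC)c(OC)c(OC)c4Oc4cc(OC)c(OC)c(OC)c4)c(OC)c3)c(OC)c2)c(OC)c1 | intermediate
21 | octamer with ring A as dimethyl 2,4,6-trihydroxy-5-aryloxybenzene-1,3-dicarboxylate, rings B to H permethylated | Oc1c(C(=O)OC)c(O)c(Oc2cc(OC)c(Oc3cc(OC)c(OC)c(OC)c3Oc3cc(OC)c(Oc4cc(OC)c(OC)c(OC)c4Oc4cc(OC)c(Oc5cc(OC)c(OC)c(OC)c5Oc5cc(OC)c(OC)c(OC)c5)c(OC)c4)c(OC)c3)c(OC)c2)c(O)c1C(=O)OC | intermediate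
22 | octamer with ring A as 2,4,6-trihydroxy-5-aryloxybenzene-1,3-dicarboxylic acid, rings B to H permethylated | Oc1c(C(=O)O)c(O)c(Oc2cc(OC)c(Oc3cc(OC)c(OC)c(OC)c3Oc3cc(OC)c(Oc4cc(OC)c(OC)c(OC)c4Oc4cc(OC)c(Oc5cc(OC)c(OC)c(OC)c5Oc5cc(OC)c(OC)c(OC)c5)c(OC)c4)c(OC)c3)c(OC)c2)c(O)c1C(=O)O | intermediate
23 | octamer with ring A as free 2,4,6-trihydroxyphenyl ether, rings B to H permethylated (octadeca-O-methyl ether of the target) | Oc1cc(O)c(Oc2cc(OC)c(Oc3cc(OC)c(OC)c(OC)c3Oc3cc(OC)c(Oc4cc(OC)c(OC)c(OC)c4Oc4cc(OC)c(Oc5cc(OC)c(OC)c(OC)c5Oc5cc(OC)c(OC)c(OC)c5)c(OC)c4)c(OC)c3)c(OC)c2)c(O)c1 | intermediate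
24 | CNP0206369.0 | Oc1cc(O)c(Oc2cc(O)c(Oc3cc(O)c(O)c(O)c3Oc3cc(O)c(Oc4cc(O)c(O)c(O)c4Oc4cc(O)c(Oc5cc(O)c(O)c(O)c5Oc5cc(O)c(O)c(O)c5)c(O)c4)c(O)c3)c(O)c2)c(O)c1 | target

Total step count: 14. Longest linear sequence: 12 steps (steps 1, 2, 4 and 6 to 14).

Steps most likely to fail:

1. Step 12 (ring A annulation). The bulky, partly enolised aryloxymalonate may be acylated too slowly, so that self-condensation of the ketodiester and methoxide-induced retro-Claisen cleavage or loss of a methoxycarbonyl group win and ring A does not close. The fallback sets out from phenol 16 and abandons the annulation. Ullmann coupling of the unhindered ring B phenoxide with 2-iodo-1,3,5-trimethoxybenzene (CuI, picolinic acid, K3PO4, DMSO, 110 °C) should give the fully methylated octamer F1. Exhaustive demethylation of F1 with BBr3 under the conditions of step 14 comes back to the route at 24.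

2. Step 7 (ether between position 2 of ring C and position 1 of ring D). Oxidative addition of the electron-rich bromide to the hindered copper phenoxide may be slow, and at the temperature then needed the formyl-activated ring B could migrate between the two ortho oxygens of ring C. The fallback sets out from bromide 7 and changes the mechanism to an oxidative coupling at room temperature. Bromine–lithium exchange (n-BuLi, THF, −78 °C), quench with B(OiPr)3 and mild NH4Cl hydrolysis should give {3,5-dimethoxy-4-[3,4,5-trimethoxy-2-(methoxymethoxy)phenoxy]phenyl}boronic acid F2. Chan–Lam coupling of F2 with phenol 11 (Cu(OAc)2, pyridine, 4 Å MS, CH2Cl2, oxygen, rt) comes back to the route at 12.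

3. Step 14 (global demethylation). Cleavage of eighteen ethers may stop at partly methylated stages, and the free polyphenol may be lost to air oxidation during aqueous isolation. The fallback sets out from 23 and isolates the product through a stable derivative. Push–pull demethylation with AlCl3/EtSH (CH2Cl2, rt) is followed by acetylation of the crude polyphenol (Ac2O, pyridine) to the henicosa-O-acetate of the target F3, which can be chromatographed on silica. Acid methanolysis of F3 (HCl generated from AcCl in MeOH, Ar, rt) comes back to the route at 24.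

Further compounds
F1 | step 12 | fully methylated octamer (2,4,6-trimethoxyphenyl ether on the position 1 oxygen of ring B of the permethylated heptamer) | COc1cc(OC)c(Oc2cc(OC)c(Oc3cc(OC)c(OC)c(OC)c3Oc3cc(OC)c(Oc4cc(OC)c(OC)c(OC)c4Oc4cc(OC)c(Oc5cc(OC)c(OC)c(OC)c5Oc5cc(OC)c(OC)c(OC)c5)c(OC)c4)c(OC)c3)c(OC)c2)c(OC)c1
F2 | step 7 | {3,5-dimethoxy-4-[3,4,5-trimethoxy-2-(methoxymethoxy)phenoxy]phenyl}boronic acid | OB(O)c1cc(OC)c(Oc2cc(OC)c(OC)c(OC)c2OCOC)c(OC)c1
F3 | step 14 | henicosa-O-acetate of CNP0206369.0 | CC(=O)Oc1cc(OC(C)=O)c(Oc2cc(OC(C)=O)c(Oc3cc(OC(C)=O)c(OC(C)=O)c(OC(C)=O)c3Oc3cc(OC(C)=O)c(Oc4cc(OC(C)=O)c(OC(C)=O)c(OC(C)=O)c4Oc4cc(OC(C)=O)c(Oc5cc(OC(C)=O)c(OC(C)=O)c(OC(C)=O)c5Oc5cc(OC(C)=O)c(OC(C)=O)c(OC(C)=O)c5)c(OC(C)=O)c4)c(OC(C)=O)c3)c(OC(C)=O)c2)c(OC(C)=O)c1
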